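Which way of charging the flask leaves the largest share of first product beside double product?

    reagent + other mono adduct → double product (k1 = 0.0095 /M/s)
    reagent + first product → double product (k2 = 0.013 /M/s)
    starting material + reagent → other mono adduct (k3 = 0.0048 /M/s)
    2 reagent → homo dimer (k4 = 0.012 /M/s)
    starting material + first product → side product (k5 = 0.49 /M/s)
    starting material + reagent → first product (k6 = 0.0067 /M/s)

common to all: time 50 min

|  | starting material | reagent | remark |
|---|---|---|---|
| south-west | 0.020 M (fed, over 20 min) | 0.0500 M | all else is in the flask from the start; the feed brings no volume worth counting |
| south | 0.020 M | 0.0500 M (fed, over 20 min) | all else is in the flask from the start; the feed brings no volume worth counting |
| north-east | 0.020 M | 0.0500 M (fed, over 2.0 min) | all else is in the flask from the start; the feed brings no volume worth counting |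
| west | 0.020 M (in portions, 2, over 20 min) | 0.0500 M | first portion at the start, last at 20 min |
| east | 0.020 M | 0.0500 M | everything together at the start |

* the best flask by share of first product in first product plus double product; "all alike" if 1.5 percentage points covers them all (south-west / south / north-east / west / east / all alike)
* share of first product in first product plus double product at the end, south-west
* share of first product in first product plus double product at the end, south
* share of first product in first product plus double product at the end, north-east
* share of first product in first product plus double product at the end, west
* share of first product in first product plus double product at the end, east

- percentages count the starting material that a species holds: one side product counts as two
- two of one species on the left: rate k times its square, two consumed each time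
- run time (south-west): 50 min

First product is the small thing in these flasks, so it can be reckoned apart from the large flow of material. Starting material and reagent form it with constant 0.0067 /M/s, and starting material removes it again with constant 0.49 /M/s. Reagent also removes it, with constant 0.013 /M/s. With the amounts as charged, one first product meets starting material at 0.00980 /s and reagent at 6.50 × 10⁻⁴ /s, so the drain through reagent is much the slower and is set aside as a correction.

The lifetime of first product against starting material is then 1.70 min, much shorter than the run of 50 min. Making and removal therefore keep level, which is the quasi-steady state. Both rates carry the amount of starting material, so it cancels, and first product stands at a steady fraction of the reagent. That fraction, constant of making over constant of removal, is 0.0137; call it the resting ratio.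

The reckoning now needs the reagent. In the east flask, at the start, reagent goes to homo dimer at 9.0 times the rate at which it goes to first product, so the dimer law alone is used as a first figure. Under that law the reciprocal of the reagent amount grows steadily, which leaves 0.0109 M after 50 min. The other steps take reagent too, so this figure stands high.

The south-west flask holds its reagent from the start, as the east flask does, so the reckoning gives both about 0.743% of the charge as first product. The reckoning stops there: the resting ratio gives a figure for first product and none for double product, so it gives no share of its own.

The forecast names south-west as best, with 16% for south-west, 13.5% for south, 11.5% for north-east, 15% for west and 11.3% for east. Its ground is this: “Feeding the starting material late leaves less time for that route”.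

The simulation gives south-west as best, with 16.0% there, 13.1% in south, 10.1% in north-east, 13.4% in west and 9.92% in east, and the forecast stands within its tolerance on each. At 50.0 min the south-west flask holds 0.587% first product and 3.09% double product, the east flask 0.607% and 5.51%, so the gap in double product is wider than that in first product. The resting ratio times the simulated reagent gives 0.560% for south-west, and for the south flask 0.774% against its simulated 0.830%.

(The numbers of this flask belong to no real substance.)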